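**Strategy.** The route rests on disconnecting the C2–C3 bond of the pyranone ring C. In the key step a chiral dirhodium carboxylate turns an open-chain α-diazoacetophenone into a carbenoid at the future C3, which inserts into a C–H bond of the O–CH2 group of a plain benzyl ether (future C2), closing ring C and setting the C2 stereocentre in one operation. The step exploits the fact that the C2–H bond is doubly activated, being benzylic to the catechol ring B and adjacent to the ring oxygen O1, and lies 1,6 to C3, which is already bonded to the C4 carbonyl on ring A. The C3 hydroxyl is then introduced trans by enolate oxidation.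

Key step: step 6

Assumption: the enantiomer of Rh2(PTTL)4 that gives the (2S)-flavanone in step 6 is fixed in a first screen, and the route is written for it. The target is (2R,3R), 2,3-trans; the flavanone of the same spatial arrangement at C2 is (2S) because the priorities at C2 change. Compounds 1, 2 and 4 are commercial.

**Step 1**
Reactants: 1 2,4-dihydroxyacetophenone; 2 geranyl bromide [(2E)-1-bromo-3,7-dimethylocta-2,6-diene]
Product: 3 1-{4-[(2E)-3,7-dimethylocta-2,6-dienyloxy]-2-hydroxyphenyl}ethan-1-one
Conditions: K2CO3, acetone, reflux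
Reagents that add atoms: none
Why: Williamson etherification should occur only at the 4-OH, which is the more acidic and free hydroxyl, because the 2-OH is held in a hydrogen bond to the acetyl group; SN2 at the primary allylic bromide keeps the E geometry.

**Step 2**
Reactants: 4 3,4-dihydroxybenzaldehyde
Product: 5 3,4-bis(tert-butyldimethylsilyloxy)benzaldehyde
Conditions: TBSCl, imidazole, DMF, rt
Reagents that add atoms: tert-butyldimethylsilyl chloride (TBSCl), CC(C)(C)[Si](C)(C)Cl
Why: Imidazole-promoted silylation caps both catechol hydroxyls as aryl silyl ethers that should tolerate the carbenoid and enolate steps and come off at the end with fluoride without harming the geranyl ether.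

**Step 3**
Reactants: 5 3,4-bis(tert-butyldimethylsilyloxy)benzaldehyde
Product: 6 [3,4-bis(tert-butyldimethylsilyloxy)phenyl]methanol
Conditions: NaBH4, THF–EtOH, 0 °C
Reagents that add atoms: none
Why: Borohydride reduction of the aldehyde to the benzylic alcohol; the aryl silyl ethers should survive the short, cold, weakly basic treatment.

**Step 4**
Reactants: 3 1-{4-[(2E)-3,7-dimethylocta-2,6-dienyloxy]-2-hydroxyphenyl}ethan-1-one; 6 [3,4-bis(tert-butyldimethylsilyloxy)phenyl]methanol
Product: 7 1-{2-[3,4-bis(tert-butyldimethylsilyloxy)benzyloxy]-4-[(2E)-3,7-dimethylocta-2,6-dienyloxy]phenyl}ethan-1-one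
Conditions: PPh3, DIAD, THF, 0 °C to rt
Reagents that add atoms: none
Why: Mitsunobu etherification, in which the phenol protonates the betaine and displaces the activated primary benzylic oxyphosphonium under neutral conditions that spare the aryl silyl ethers; this installs the OCH2 carbon that becomes C2.

**Step 5**
Reactants: 7 1-{2-[3,4-bis(tert-butyldimethylsilyloxy)benzyloxy]-4-[(2E)-3,7-dimethylocta-2,6-dienyloxy]phenyl}ethan-1-one
Product: 10 2-diazo-1-{2-[3,4-bis(tert-butyldimethylsilyloxy)benzyloxy]-4-[(2E)-3,7-dimethylocta-2,6-dienyloxy]phenyl}ethan-1-one, via lithium enolate 8 (not isolated), via trifluoroacetyl diketone 9 (not isolated)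
Conditions: LiN(SiMe3)2, THF, −78 °C; CF3CO2CH2CF3; aq. HCl work-up; then MsN3, Et3N, H2O, MeCN, rt
Reagents that add atoms: methanesulfonyl azide, CS(=O)(=O)N=[N+]=[N-] (the two diazo nitrogens of 10); LiN(SiMe3)2, [Li+].C[Si](C)(C)[N-][Si](C)(C)C (lithium of 8 only); 2,2,2-trifluoroethyl trifluoroacetate, O=C(OCC(F)(F)F)C(F)(F)F (trifluoroacetyl group of 9 only)
Why: Detrifluoroacetylative diazo transfer: Claisen trifluoroacetylation of the kinetic lithium enolate activates the methyl group as a 1,3-diketone, which undergoes Regitz diazo transfer from mesyl azide with loss of the trifluoroacetyl group as its sulfonamide, giving the terminal α-diazoketone.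

**Step 6**
Reactants: 10 2-diazo-1-{2-[3,4-bis(tert-butyldimethylsilyloxy)benzyloxy]-4-[(2E)-3,7-dimethylocta-2,6-dienyloxy]phenyl}ethan-1-one
Product: 11 (2S)-2-[3,4-bis(tert-butyldimethylsilyloxy)phenyl]-7-[(2E)-3,7-dimethylocta-2,6-dienyloxy]-2,3-dihydro-4H-chromen-4-one
Conditions: Rh2(PTTL)4 [dirhodium tetrakis(N-phthaloyl-tert-leucinate)] (1 mol %, used as whichever enantiomer delivers the 2S configuration), CH2Cl2, 0 °C, slow addition of 10 at high dilution
Reagents that add atoms: none
Why: The divalent rhodium catalyst expels N2 from 10 to give an electrophilic carbenoid at the future C3, which inserts into one of the two enantiotopic C–H bonds of the OCH2Ar group through a concerted, hydride-transfer-like three-centre transition state, forming C2–C3 and passing the hydrogen to C3. The closest known reaction type is the dirhodium-catalysed intramolecular C–H insertion of ortho-alkoxyaryl α-diazoketones to chroman-4-ones, including enantioselective variants with chiral carboxylate ligands. Ring C closes by 1,6-C–H insertion to a six-membered ring, the usual 1,5-site being the oxygen O1, which carries no hydrogen. The C2 stereocentre is controlled by the chiral carboxylate ligand sphere, which selects between the enantiotopic hydrogens, and insertion proceeds with retention at carbon; C3 becomes CH2, so no second centre arises. The step needs C–H insertion to beat attack of the carbenoid on the O1 lone pair (oxonium ylide, then 1,2-benzyl shift to a benzofuranone), cyclopropanation of the geranyl alkenes and carbene dimerisation. The C2–H bond is the most hydridic bond within reach, O1 is a poor donor because it is conjugated with the aroyl ring, the geranyl chain sits para to the acyl group and cannot reach the carbenoid within the molecule, and slow addition at high dilution suppresses bimolecular paths.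

**Step 7**
Reactants: 11 (2S)-2-[3,4-bis(tert-butyldimethylsilyloxy)phenyl]-7-[(2E)-3,7-dimethylocta-2,6-dienyloxy]-2,3-dihydro-4H-chromen-4-one
Product: 13 (2R,3R)-2-[3,4-bis(tert-butyldimethylsilyloxy)phenyl]-7-[(2E)-3,7-dimethylocta-2,6-dienyloxy]-3-hydroxy-2,3-dihydro-4H-chromen-4-one, via potassium enolate 12 (not isolated)
Conditions: KN(SiMe3)2, THF, −78 °C; 3-phenyl-2-(phenylsulfonyl)oxaziridine, −78 °C; sat. NH4Cl quench at −78 °C
Reagents that add atoms: 3-phenyl-2-(phenylsulfonyl)oxaziridine (Davis oxaziridine), O=S(=O)(c1ccccc1)N1OC1c1ccccc1 (the C3 oxygen); KN(SiMe3)2, [K+].C[Si](C)(C)[N-][Si](C)(C)C (potassium of 12 only)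
Why: Davis enolate hydroxylation: the potassium enolate, formed at −78 °C where β-elimination of the O1 phenoxide should be slow, attacks the oxaziridine oxygen on the face anti to the C2 aryl group, giving the 2,3-trans (2R,3R) alcohol, which is also the more stable diastereomer, and the oxaziridine should not epoxidise the geranyl alkenes at this temperature.

**Step 8**
Reactants: 13 (2R,3R)-2-[3,4-bis(tert-butyldimethylsilyloxy)phenyl]-7-[(2E)-3,7-dimethylocta-2,6-dienyloxy]-3-hydroxy-2,3-dihydro-4H-chromen-4-one
Product: 14 (2R,3R)-2-(3,4-dihydroxyphenyl)-7-[(2E)-3,7-dimethylocta-2,6-dienyloxy]-3-hydroxy-2,3-dihydro-4H-chromen-4-one (target)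
Conditions: Bu4NF, AcOH (1:1), THF, 0 °C, under argon
Reagents that add atoms: none
Why: Fluoride cleavage of the two aryl silyl ethers; acetic acid buffering keeps the medium non-basic, so the trans-dihydroflavonol should not epimerise or ring-open and the geranyl ether stays intact.

**Compound list**

1 | 2,4-dihydroxyacetophenone | CC(=O)c1ccc(O)cc1O | starting material
2 | geranyl bromide | CC(C)=CCC/C(C)=C/CBr | starting material
3 | 1-{4-[(2E)-3,7-dimethylocta-2,6-dienyloxy]-2-hydroxyphenyl}ethan-1-one | CC(C)=CCC/C(C)=C/COc1ccc(C(C)=O)c(O)c1 | intermediate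
4 | 3,4-dihydroxybenzaldehyde | O=Cc1ccc(O)c(O)c1 | starting material
5 | 3,4-bis(tert-butyldimethylsilyloxy)benzaldehyde | O=Cc1ccc(O[Si](C)(C)C(C)(C)C)c(O[Si](C)(C)C(C)(C)C)c1 | intermediate
6 | [3,4-bis(tert-butyldimethylsilyloxy)phenyl]methanol | OCc1ccc(O[Si](C)(C)C(C)(C)C)c(O[Si](C)(C)C(C)(C)C)c1 | intermediate
7 | 1-{2-[3,4-bis(tert-butyldimethylsilyloxy)benzyloxy]-4-(geranyloxy)phenyl}ethan-1-one | CC(C)=CCC/C(C)=C/COc1ccc(C(C)=O)c(OCc2ccc(O[Si](C)(C)C(C)(C)C)c(O[Si](C)(C)C(C)(C)C)c2)c1 | intermediate
8 | lithium enolate of 7 | CC(C)=CCC/C(C)=C/COc1ccc(C(=C)[O-])c(OCc2ccc(O[Si](C)(C)C(C)(C)C)c(O[Si](C)(C)C(C)(C)C)c2)c1.[Li+] | intermediate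
9 | 4,4,4-trifluoro-1-{2-[3,4-bis(tert-butyldimethylsilyloxy)benzyloxy]-4-(geranyloxy)phenyl}butane-1,3-dione | CC(C)=CCC/C(C)=C/COc1ccc(C(=O)CC(=O)C(F)(F)F)c(OCc2ccc(O[Si](C)(C)C(C)(C)C)c(O[Si](C)(C)C(C)(C)C)c2)c1 | intermediate
10 | 2-diazo-1-{2-[3,4-bis(tert-butyldimethylsilyloxy)benzyloxy]-4-(geranyloxy)phenyl}ethan-1-one | CC(C)=CCC/C(C)=C/COc1ccc(C(=O)C=[N+]=[N-])c(OCc2ccc(O[Si](C)(C)C(C)(C)C)c(O[Si](C)(C)C(C)(C)C)c2)c1 | intermediate
11 | (2S)-2-[3,4-bis(tert-butyldimethylsilyloxy)phenyl]-7-(geranyloxy)-2,3-dihydro-4H-chromen-4-one | CC(C)=CCC/C(C)=C/COc1ccc2c(c1)O[C@H](c1ccc(O[Si](C)(C)C(C)(C)C)c(O[Si](C)(C)C(C)(C)C)c1)CC2=O | intermediate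
12 | potassium enolate of 11 | CC(C)=CCC/C(C)=C/COc1ccc2c(c1)O[C@H](c1ccc(O[Si](C)(C)C(C)(C)C)c(O[Si](C)(C)C(C)(C)C)c1)C=C2[O-].[K+] | intermediate
13 | (2R,3R)-2-[3,4-bis(tert-butyldimethylsilyloxy)phenyl]-7-(geranyloxy)-3-hydroxy-2,3-dihydro-4H-chromen-4-one | CC(C)=CCC/C(C)=C/COc1ccc2c(c1)O[C@H](c1ccc(O[Si](C)(C)C(C)(C)C)c(O[Si](C)(C)C(C)(C)C)c1)[C@@H](O)C2=O | intermediate
14 | (2R,3R)-2-(3,4-dihydroxyphenyl)-7-[(2E)-3,7-dimethylocta-2,6-dienyloxy]-3-hydroxy-2,3-dihydro-4H-chromen-4-one | CC(C)=CCC/C(C)=C/COc1ccc2c(c1)O[C@H](c1ccc(O)c(O)c1)[C@@H](O)C2=O | target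

**Total step count:** 8.
**Longest linear sequence:** 7 steps (steps 2, 3, 4, 5, 6, 7 and 8, from compound 4).

**Steps most likely to fail**

Step 6. The carbenoid may be captured by the O1 lone pair and rearrange by 1,2-benzyl shift faster than it inserts, or the two enantiotopic C–H bonds may be poorly discriminated. The fallback keeps the same ring closure but makes C2 a cation instead of using a carbenoid. Setting out from 7, O-acetylation of its potassium enolate (KN(SiMe3)2, Ac2O, THF, −78 °C) should give the enol acetate F1. Oxidative cleavage of the benzylic ether C–H with DDQ (2,6-dichloropyridine, LiClO4, 1,2-dichloroethane, rt) should give a cation at the future C2, stabilised by the silyloxyaryl ring and O1. The enol acetate carbon should trap it to close the C2–C3 bond and, after loss of the acetyl group, give the racemic flavanone F2. Preparative HPLC on a chiral stationary phase then returns to the route at 11.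

Step 7. The enolate may ring-open by β-elimination of the phenoxide, which would erode the C2 configuration, or the oxidant may attack both faces. The fallback avoids a free enolate. Setting out from 11, soft enolisation (Me3SiOTf, Et3N, CH2Cl2, 0 °C) should give the trimethylsilyl enol ether F3. One equivalent of dimethyldioxirane at −78 °C (Rubottom oxidation) should epoxidise this most electron-rich alkene anti to the C2 aryl group to the silyloxy oxirane F4. This rearranges by silyl shift to the 3-trimethylsilyloxy ketone F5. Mild acid (citric acid, MeOH, 0 °C) removes the trimethylsilyl group and returns to the route at 13.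

Step 4. The hydrogen-bonded phenol may be too weak a nucleophile and the activated alcohol may be consumed by the hydrazide instead. The fallback replaces the redox condensation by a two-stage alkylation. Setting out from 6, Appel bromination (CBr4, PPh3, CH2Cl2, 0 °C) should give the benzylic bromide F6. Used at once in a Williamson alkylation of phenol 3 (K2CO3, acetone, rt to 50 °C), it returns to the route at 7.

**Further compounds**

F1 | step 6 | 1-{2-[3,4-bis(tert-butyldimethylsilyloxy)benzyloxy]-4-(geranyloxy)phenyl}ethenyl acetate | CC(C)=CCC/C(C)=C/COc1ccc(C(=C)OC(C)=O)c(OCc2ccc(O[Si](C)(C)C(C)(C)C)c(O[Si](C)(C)C(C)(C)C)c2)c1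
F2 | step 6 | racemic 2-[3,4-bis(tert-butyldimethylsilyloxy)phenyl]-7-(geranyloxy)-2,3-dihydro-4H-chromen-4-one | CC(C)=CCC/C(C)=C/COc1ccc2c(c1)OC(c1ccc(O[Si](C)(C)C(C)(C)C)c(O[Si](C)(C)C(C)(C)C)c1)CC2=O
F3 | step 7 | (2S)-2-[3,4-bis(tert-butyldimethylsilyloxy)phenyl]-7-(geranyloxy)-4-(trimethylsilyloxy)-2H-chromene | CC(C)=CCC/C(C)=C/COc1ccc2c(c1)O[C@H](c1ccc(O[Si](C)(C)C(C)(C)C)c(O[Si](C)(C)C(C)(C)C)c1)C=C2O[Si](C)(C)C
F4 | step 7 | 3,4-epoxy-4-(trimethylsilyloxy) derivative of F3, oxirane oxygen anti to the C2 aryl group | CC(C)=CCC/C(C)=C/COc1ccc2c(c1)O[C@H](c1ccc(O[Si](C)(C)C(C)(C)C)c(O[Si](C)(C)C(C)(C)C)c1)[C@H]3O[C@@]23O[Si](C)(C)C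
F5 | step 7 | (2R,3R)-2-[3,4-bis(tert-butyldimethylsilyloxy)phenyl]-7-(geranyloxy)-3-(trimethylsilyloxy)-2,3-dihydro-4H-chromen-4-one | CC(C)=CCC/C(C)=C/COc1ccc2c(c1)O[C@H](c1ccc(O[Si](C)(C)C(C)(C)C)c(O[Si](C)(C)C(C)(C)C)c1)[C@@H](O[Si](C)(C)C)C2=O
F6 | step 4 | 4-(bromomethyl)-1,2-bis(tert-butyldimethylsilyloxy)benzene | BrCc1ccc(O[Si](C)(C)C(C)(C)C)c(O[Si](C)(C)C(C)(C)C)c1
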